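Conventions used throughout: C1 ketone carbon; C2 CH bridgehead; C3=C4 alkene bridge (methyl on C4); C5 quaternary bridgehead; C6 lactone O–CH; C7–C9 rest of ring B; C10 methyl-bearing quaternary carbon; C11/C12 lactone α-carbon and carbonyl; C1′ (CH2) and C2′ (CH) the saturated bridge; C3′ the alkene carbon on C2′. "The branch" is the 6-methylhepta-1,5-dien-2-yl group; PMB is 4-methoxybenzyl.

## Analysis of the target

The target is a C25 keto lactone built on a bicyclo[2.2.2]oct-5-en-2-one with bridgeheads C2 and C5 and three bridges: C1(=O)–C10, C3=C4 and C2′–C1′. This bicycle shares the C5–C10 bond with a cyclohexane (ring B: C5, C6, C7, C8, C9, C10), and ring B carries a cis-fused α-methyl-γ-butyrolactone across C6–C7. There are seven stereocentres (C2, C5, C10, C2′, C6, C7, C11). The branch on C2′ points toward the ketone bridge and away from the alkene bridge. C9 leaves C10 on the side of the saturated bridge, so the C10 methyl faces the C3=C4 bridge. The lactone oxygen on C6 and C11 on C7 are cis to each other and on the same face of ring B as the C10 methyl, and the C11 methyl is trans to C8 (convex face of the lactone). The sensitive groups are the skipped diene of the branch (no hydrogenation, ozonolysis, strong acid or free halogen), the lactone with its epimerisable C11, and a hindered, non-enolisable but reducible C1 ketone. The synthesis is hard because C5 and C10 are vicinal quaternary carbons inside a congested bicycle, because only one of the seven stereocentres can come from a pool, and because four C=C bonds and three carbonyl groups must be told apart. The strategy rests on the ring C1–C2–C2′–C1′–C5–C10: it has the carvone pattern (ketone next to the methyl-bearing carbon, an isopropenyl-type branch para to that carbon), and C2 and C5 are spanned by a two-carbon bridge, so the bicycle is a formal [4+2] adduct of a carvone-derived 2-oxido diene and an acrylate.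

## Retrosynthetic reasoning

**C11–CH3.** The last bond cut in 35 is the C11–methyl bond, which leads to lactone 33. C11 is the only enolisable carbon of 33, because the C1 ketone has a bridgehead and a quaternary neighbour. In a cis-fused γ-lactone an electrophile enters from the convex face, which is where 35 carries the methyl group. The base-sensitive centre is therefore made last, by plain enolate methylation.

**C7–C11 and the lactone carbonyl.** Lactone 33 is traced through cyclic acetal 32 and bromoacetal 31 to allylic alcohol 30. The C7–C11 bond is cut as a 5-exo radical cyclisation of a two-carbon unit tethered to the C6 oxygen. Cutting here rather than at C6–O lets the C6 centre deliver C11 to its own face, which enforces the cis fusion and sets C7. The carbonyl is carried as an acetal until all hydride chemistry is over. The forward reaction needs a C7=C8 alkene next to a C6 hydroxyl that is syn to the C10 methyl.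

**C7=C8 and C6–C7.** Alcohol 30 comes from enone 29 by 1,2-reduction, and 29 from the ring-closing metathesis product 28. Opening 28 gives diene 27, and removing the vinyl group from C6 gives keto aldehyde 26. Metathesis is chosen because it forms ring B across the congested C5–C10 bond from two simple appendages and leaves exactly the alkene that the lactone annulation needs. The addition that makes C6–C7 cannot be trusted to set C6, so C6 is passed through the sp2 state (29) and set by hydride attack anti to the axial C10 methyl.

**Adjustment at C3/C4 and C6 (26 back to 17).** The C3=C4 methyl alkene of 26 is traced to the C4 ester of 17. Selenenylation and selenoxide elimination (19, 21) give the alkene; reduction of the conjugated ester and hydride displacement of allylic sulfonate 23 give the methyl group (22, 24). These steps come before ring B and the lactone because they use strong hydride donors. They also come before removal of the PMB group (25), because a free C6 hydroxyl would lactonise onto the neighbouring C4 ester. The C1 ketone is reduced on the way and is restored together with the C6 aldehyde in one oxidation (25 to 26).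

**C9–C10.** Removing the allyl group from 17 gives keto ester 15. C10 is the only enolisable position of 15, so the bond is made regiospecifically. The endo ester on C4 blocks the face turned toward the C3–C4 bridge, which should send the allyl group to the side of the saturated bridge.

**C2–C3 and C4–C5 (key disconnection).** Keto ester 15 is cut across the two-carbon bridge into enone 10 and methyl acrylate 11. One anionic [4+2] annulation then provides both bonds, the bicyclo[2.2.2]octanone, the quaternary bridgehead C5 and the configuration of C2, C4 and C5 relative to C2′. No other cut through the bicycle removes as much complexity while leaving a monocyclic precursor with a single, pool-derived stereocentre. The forward reaction must deprotonate 10 at C2 (α′) and not at a γ-position, add to 11 anti to the branch, and then close onto a fully substituted β-carbon.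

**Enone 10 from (R)-carvone 1.** Enone 10 is a carvone whose carbonyl has moved to the other side of the methyl-bearing carbon, with a protected hydroxymethyl group on the old carbonyl carbon and a prenyl-extended isopropenyl group. The transposition is cut as oxidative rearrangement of tertiary allylic alcohol 9, which goes back to 1,2-addition of organolithium 6 (from stannane 5, made from 3 and 4). The side chain is cut next to the former isopropenyl methyl carbon. Allylic chloride 2 is made directly from 1 and is coupled only after the 1,2-addition (7 to 8), when no carbonyl group is present, with an allyl nucleophile that cannot give regioisomers. Cross-metathesis then turns the terminal alkene of 8 into the trisubstituted one (9). Because the carbonyl changes sides, (R)-carvone 1 gives the (S)-enone 10 with the arrangement needed at C2′.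

## Alternatives that were turned down

**Alternative 1:** Ring B would be closed last at C8–C9. The precursor is acid A2, in which C10 carries a carboxymethyl arm and C5 a propenoyl group (C6 carbonyl, C7=C8). In the forward step, visible-light photoredox oxidation of the carboxylate and decarboxylation leave a primary C9 radical, which adds 6-endo to C8, the terminal carbon of the enone; reduction and protonation of the α-keto radical give diketone A1.
- For it: the conditions are neutral, a nucleophilic radical meets an electron-poor alkene, and the new bond forms at an unhindered CH2. Ring B closes in one step, which is shorter than the vinyl addition and metathesis used here (steps 15 and 16).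
- Against it: an unstabilised primary radical is the least favourable class for oxidative decarboxylation. The C9 radical sits in the cleft between the ketone bridge and the saturated bridge, about as close to the C3′ methylene as to C8, so capture by the side-chain alkene competes. A1 arrives with C6 as a ketone and C7 as a bare CH2, so O6, C7–C11 and C11 would still have to be set by enolate alkylation and reduction under substrate control.
- Comparison: A2 still needs the bicyclic core with both quaternary carbons, for which the annulation of step 7 plus a C10 alkylation remains the obvious source. The chosen route gives up the one-step closure and gains a C7=C8 alkene next to a C6 oxygen in 30, which locks the lactone fusion as cis.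

**Alternative 2:** The bicycle would be closed at C1′–C2′. The precursor is formyl cyclohexenone A4, which already holds ring B and the lactone, a formyl group (C1′) on C5, and a (Z)-trisubstituted alkenyl chain on C2. In the forward step, a dialkylaluminium chloride-type Lewis acid promotes a carbonyl-ene reaction: C1′ bonds to C2′ while a hydrogen of the allylic methyl group passes to oxygen, giving the C1′ alcohol A3 with the exocyclic methylene in place.
- For it: the bicycle and the 1,1-disubstituted alkene appear in one step at the end. The acid-sensitive diene therefore does not have to survive a long sequence, and on that point it is stronger than the present route, which carries the branch from step 5 onward.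
- Against it: C2 of A4 is α to the ketone and doubly allylic, so it can epimerise or slip into conjugation. The alkene must be made as the pure Z isomer. The ene transition state must place the bulky C3′ substituent toward the ketone bridge, for which there is no clear bias. The Lewis acid must pick the aldehyde over the ketone and the lactone without starting cationic cyclisation of the distal alkene. The C1′ hydroxyl of A3 is superfluous, and its radical removal would generate a homoallylic radical next to C2′, which is prone to 1,2-vinyl shift.
- Comparison: in the chosen strategy C2′ comes from the chiral pool, the bridge is built from a carbon that never bears oxygen, and no deoxygenation is needed.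

**Alternative 3:** C9–C10 would be formed intramolecularly. The precursor is iodide A6, the bicyclic keto ester of the annulation carrying a silyloxy-iodobutyl chain (C6 to C9) on C5. In the forward step, a hindered potassium amide base forms the C10 enolate, which displaces the primary iodide in a 6-exo-tet closure to give tricycle A5.
- For it: an intramolecular alkylation is the more dependable way to build a quaternary carbon beside another one, and on that point it is stronger than the intermolecular allylation of step 8. It also needs no metathesis catalyst in the presence of a polyene.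
- Against it: the face of C10 is still decided by the endo ester and not by the tether, so nothing is gained in stereocontrol. The four-carbon chain with a C6 stereocentre has to be built on a neopentyl aldehyde first. As drawn, the C6 oxygen of A5 lies on the face of ring B opposite to the C10 methyl, epimeric to what the lactone needs. Ring B arrives saturated, so C7 can only be functionalised after desilylation, oxidation to the C6 ketone, alkylation and reduction. A liberated C6 oxygen also sits gauche to the C4 ester and can lactonise onto it.
- Comparison: the chosen route accepts a harder C–C bond formation at C10 but uses a small, reactive electrophile, and its ring closure leaves the C7=C8 handle that A5 lacks.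

Key step: step 7

Remark on the chemistry: centres that are later planarised or re-set are left undefined in names and SMILES (C1 of 7–9, C4 of 19 and 20, C1 of 22–25, C6 of 27 and 28, the acetal carbon of 31 and 32). Compound 15 is drawn as the more stable C10 epimer, and its C10 epimer would serve equally.

## Route

Step 1
Reactants: 1 (R)-carvone
Product: 2 (5R)-5-(3-chloroprop-1-en-2-yl)-2-methylcyclohex-2-en-1-one
Conditions: Ca(OCl)2, solid CO2, CH2Cl2–H2O, 0 °C
Reagents that add atoms: calcium hypochlorite, [Ca+2].[O-]Cl.[O-]Cl
Why: Ene-type allylic chlorination by HOCl formed in situ; the electron-rich 1,1-disubstituted alkene reacts while the enone alkene is deactivated, and loss of a methyl proton gives the rearranged allylic chloride. The ring stereocentre is not touched.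

Step 2
Reactants: 3 4-methoxybenzyl alcohol; 4 tributyl(iodomethyl)stannane
Product: 5 tributyl{[(4-methoxybenzyl)oxy]methyl}stannane
Conditions: NaH, THF–DMF, 0 °C → rt
Reagents that add atoms: none
Why: Williamson etherification; the sodium alkoxide of 3 displaces the primary iodide of 4 (SN2).

Step 3
Reactants: 2 (5R)-5-(3-chloroprop-1-en-2-yl)-2-methylcyclohex-2-en-1-one; 5 tributyl{[(4-methoxybenzyl)oxy]methyl}stannane
Product: 7 (5R)-5-(3-chloroprop-1-en-2-yl)-1-{[(4-methoxybenzyl)oxy]methyl}-2-methylcyclohex-2-en-1-ol (C1 epimers), via alkoxymethyllithium 6 (not isolated)
Conditions: 5, nBuLi, THF, −78 °C; then 2, −78 °C; H2O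
Reagents that add atoms: none
Why: Tin–lithium exchange gives the α-alkoxy organolithium 6, which adds 1,2 to the enone carbonyl at −78 °C much faster than it substitutes the allylic chloride. The new carbinol centre is not controlled and is erased in step 6.

Step 4
Reactants: 7 (5R)-5-(3-chloroprop-1-en-2-yl)-1-{[(4-methoxybenzyl)oxy]methyl}-2-methylcyclohex-2-en-1-ol
Product: 8 (5R)-5-(hexa-1,5-dien-2-yl)-1-{[(4-methoxybenzyl)oxy]methyl}-2-methylcyclohex-2-en-1-ol (C1 epimers)
Conditions: allylmagnesium bromide (3 equiv), THF, 0 °C → rt; H2O
Reagents that add atoms: allylmagnesium bromide, C=CC[Mg]Br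
Why: Coupling of an allyl Grignard reagent with an allylic chloride after the first equivalent has formed the magnesium alkoxide. The electrophile is a 2-substituted allyl unit and the nucleophile the parent allyl group, so SN2 and SN2′ pathways give the same 1,5-diene.

Step 5
Reactants: 8 (5R)-5-(hexa-1,5-dien-2-yl)-1-{[(4-methoxybenzyl)oxy]methyl}-2-methylcyclohex-2-en-1-ol
Product: 9 (5R)-1-{[(4-methoxybenzyl)oxy]methyl}-2-methyl-5-(6-methylhepta-1,5-dien-2-yl)cyclohex-2-en-1-ol (C1 epimers)
Conditions: RuCl2(=CHPh)(PCy3)(H2IMes) (second-generation Grubbs catalyst, 3 mol %), 2-methylbut-2-ene–CH2Cl2, 35 °C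
Reagents that add atoms: 2-methylbut-2-ene, CC=C(C)C
Why: Olefin cross-metathesis; only the monosubstituted alkene enters the catalytic cycle, the 1,1-disubstituted and ring alkenes being too hindered. The large excess of 2-methylbut-2-ene caps it as the dimethyl-substituted alkene.

Step 6
Reactants: 9 (5R)-1-{[(4-methoxybenzyl)oxy]methyl}-2-methyl-5-(6-methylhepta-1,5-dien-2-yl)cyclohex-2-en-1-ol
Product: 10 (5S)-3-{[(4-methoxybenzyl)oxy]methyl}-2-methyl-5-(6-methylhepta-1,5-dien-2-yl)cyclohex-2-en-1-one
Conditions: pyridinium chlorochromate (C5H5NH)[CrO3Cl], 4 Å molecular sieves, CH2Cl2, rt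
Reagents that add atoms: pyridinium chlorochromate (supplies the carbonyl oxygen), [O-][Cr](=O)(=O)Cl.c1cc[nH+]cc1
Why: Oxidative allylic transposition (Babler–Dauben oxidation); the tertiary chromate ester shifts [3,3] to the secondary allylic chromate, which is oxidised to the β,β-disubstituted enone. Both C1 epimers converge and the carvone stereocentre, now C5 of the enone, is untouched.

Step 7
Reactants: 10 (5S)-3-{[(4-methoxybenzyl)oxy]methyl}-2-methyl-5-(6-methylhepta-1,5-dien-2-yl)cyclohex-2-en-1-one; 11 methyl acrylate
Product: 15 bicyclo[2.2.2]octanone keto ester (C1 ketone; C10–H with its methyl toward the C1′–C2′ bridge; CH2OPMB on C5; CO2Me on C4 endo, syn to the C1–C10 bridge; branch on C2′ syn to the C1–C10 bridge), via lithium dienolate 12 (not isolated), via acyclic ester enolate 13 (not isolated), via bicyclic ketone enolate 14 (not isolated)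
Conditions: LiN(iPr)2 (1.1 equiv), THF, −78 °C; 11 (1.2 equiv), −78 °C → rt; AcOH
Reagents that add atoms: none
Why: LiN(iPr)2 removes a C2 proton under kinetic control to give the cross-conjugated dienolate 12; its C2 terminus adds to the β-carbon of 11 (bond C2–C3), and the ester enolate 13 so formed adds intramolecularly to C5, the β-carbon of the regenerated enone (bond C4–C5), giving ketone enolate 14, which is protonated at C10 on quench. The closest known reaction type is the double Michael (stepwise anionic [4+2]) annulation of cyclohexenone α′-dienolates with acrylates to bicyclo[2.2.2]octan-2-ones, established for carvone-type enones and for enones with a substituted β-carbon. The ring closure is the second Michael addition, 6-endo-trig for the ring C1–C2–C3–C4–C5–C10 that contains the accepting C5=C10 bond (6-exo-trig for the ring through C2′ and C1′), and because it is intramolecular it can create the quaternary bridgehead. C2 is set by approach of 11 anti to the branch on the neighbouring C2′, the only stereocentre of 10; C5 follows necessarily, since the two-carbon bridge can only span one face of the ring; C4 takes the ester endo (syn to the C1–C10 bridge) through the compact, lithium-bridged transition state of the closure; C10 is set on protonation, is expected with the methyl away from the ester, and is planarised again in step 8. The step needs α′ over γ deprotonation (hindered amide base at −78 °C), face selectivity at C2 (the C2′ branch), and closure faster than acrylate oligomerisation (intramolecular second addition, only a slight excess of 11).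

Step 8
Reactants: 15 bicyclo[2.2.2]octanone keto ester
Product: 17 C10-allyl keto ester (allyl group on C10 toward the C1′–C2′ bridge; C10 methyl toward the C3–C4 bridge), via potassium enolate 16 (not isolated)
Conditions: KN(SiMe3)2, THF, −78 °C; allyl bromide, −78 → 0 °C
Reagents that add atoms: allyl bromide, C=CCBr
Why: Ketone enolate alkylation; the silylamide removes only the C10 proton (C2 is a bridgehead and the ester α-proton is less acidic), and enolate 16 is allylated at carbon. The endo ester on C4 shields the face of C10 turned toward the C3–C4 bridge, so the allyl group (C9) should enter from the C1′–C2′ side and set the quaternary centre as in the target.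

Step 9
Reactants: 17 C10-allyl keto ester
Product: 19 C4-phenylselanyl ester (C4 epimers), via lithium ester enolate 18 (not isolated)
Conditions: LiN(iPr)2, THF, −78 °C; PhSeSePh, −78 °C
Reagents that add atoms: diphenyl diselenide, c1ccc(cc1)[Se][Se]c1ccccc1
Why: α-Selenenylation of an ester enolate; with C10 quaternary and C2 a bridgehead the ketone cannot enolise, so only C4 is deprotonated. The diselenide does not add to the alkenes, and −78 °C avoids retro-Michael opening of enolate 18; the C4 configuration is irrelevant.

Step 10
Reactants: 19 C4-phenylselanyl ester
Product: 21 C3=C4 enoate (methyl ester on C4), via selenoxide 20 (not isolated)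
Conditions: NaIO4, NaHCO3, THF–MeOH–H2O, 0 °C → rt
Reagents that add atoms: none
Why: Selenide oxidation and selenoxide syn-elimination; C5 is quaternary, so the only β-hydrogens are on C3 and the C3=C4 enoate is the sole possible alkene. Periodate does not epoxidise the other alkenes.

Step 11
Reactants: 21 C3=C4 enoate
Product: 22 diol (CH2OH on C4; C1 carbinol, C1 epimers; PMB ether on C6 retained)
Conditions: iBu2AlH (4 equiv), CH2Cl2, −78 → 0 °C; aqueous potassium sodium tartrate
Reagents that add atoms: none
Why: Hydride reduction; the enoate is reduced 1,2 to the primary allylic alcohol and the C1 ketone to the secondary alcohol, whose configuration is irrelevant because it is reoxidised in step 14. The PMB ether and all alkenes are inert.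

Step 12
Reactants: 22 diol
Product: 24 C4-methyl alkene (C3=C4 with CH3 on C4; C1–OH; C6–OPMB), via allylic mesylate 23 (not isolated)
Conditions: MsCl (1.05 equiv), Et3N, THF, −30 °C; then LiEt3BH, −30 → 0 °C
Reagents that add atoms: none
Why: Selective sulfonylation of the primary allylic hydroxyl (the C1 hydroxyl is secondary and flanked by a quaternary carbon), then SN2 hydride displacement, turns CH2OH into the C4 methyl group without moving the double bond.

Step 13
Reactants: 24 C4-methyl alkene
Product: 25 C1,C6-diol
Conditions: DDQ, CH2Cl2–pH 7 buffer, 0 °C
Reagents that add atoms: none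
Why: Oxidative cleavage of the PMB ether through the benzylic oxocarbenium ion and its hydrolysis; isolated alkenes and the free C1 hydroxyl are tolerated under buffered conditions. The C4 ester that could have lactonised onto the C6 hydroxyl is gone by now.

Step 14
Reactants: 25 C1,C6-diol
Product: 26 keto aldehyde (C1 ketone; formyl group C6 on C5)
Conditions: Dess–Martin periodinane (3 equiv), CH2Cl2, rt
Reagents that add atoms: none
Why: Double Dess–Martin oxidation gives the C6 aldehyde and restores the C1 ketone. No lactol can form between the two positions, because C1 and C6 are antiperiplanar about C10–C5, and the aldehyde on quaternary C5 cannot enolise.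

Step 15
Reactants: 26 keto aldehyde
Product: 27 C6 vinyl carbinol (C6 epimers)
Conditions: vinylmagnesium bromide (1.3 equiv), THF, −78 °C; H2O
Reagents that add atoms: vinylmagnesium bromide, C=C[Mg]Br
Why: Grignard addition; the aldehyde is far more electrophilic than the C1 ketone, which is flanked by quaternary C10 and bridgehead C2 and screened by the branch. The C6 configuration is not relied upon and is corrected in steps 17 and 18.

Step 16
Reactants: 27 C6 vinyl carbinol
Product: 28 ring-B cyclohexenol (C7=C8; C6 epimers)
Conditions: RuCl2(=CHPh)(PCy3)2 (first-generation Grubbs catalyst, 5 mol %), CH2Cl2 (0.005 M), 40 °C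
Reagents that add atoms: none
Why: Ring-closing metathesis of the two monosubstituted alkenes closes ring B as a cyclohexene with loss of ethene. The first-generation catalyst does not engage the 1,1-disubstituted or trisubstituted alkenes, and the vicinal quaternary carbons favour closure.

Step 17
Reactants: 28 ring-B cyclohexenol
Product: 29 ring-B enone (C6 ketone; C7=C8)
Conditions: Dess–Martin periodinane, CH2Cl2, rt
Reagents that add atoms: none
Why: Oxidation of the allylic alcohol to the enone removes the uncontrolled C6 centre.

Step 18
Reactants: 29 ring-B enone
Product: 30 allylic alcohol (C6–OH syn to the C10 methyl and to the C3=C4 bridge; C7=C8)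
Conditions: NaBH4, CeCl3·7H2O, MeOH, −78 °C
Reagents that add atoms: none
Why: Luche 1,2-reduction; in the half-chair of ring B the C10 methyl is axial and 1,3 to C6, so hydride should enter from the opposite face (that of C1′) and place the hydroxyl syn to the C10 methyl, as the lactone needs. The hindered C1 ketone should react much more slowly at −78 °C.

Step 19
Reactants: 30 allylic alcohol
Product: 31 bromoacetal (C6–O–CH(OEt)–CH2Br; acetal carbon epimers)
Conditions: ethyl vinyl ether, Br2, CH2Cl2, −78 °C; then 30, PhNMe2, −78 °C → rt
Reagents that add atoms: ethyl vinyl ether, C=COCC; bromine, BrBr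
Why: Acetalisation of the hindered alcohol by the α-bromo oxocarbenium ion from preformed 1,2-dibromoethyl ethyl ether (first half of the Ueno–Stork sequence). Preforming the dibromide keeps free bromine away from the alkenes of 30.

Step 20
Reactants: 31 bromoacetal
Product: 32 tetracyclic ethyl acetal (cis-fused 2-ethoxytetrahydrofuran on C6–C7; C11 on C7 syn to O6; acetal carbon epimers)
Conditions: Bu3SnH, AIBN (cat.), benzene (0.02 M), 80 °C
Reagents that add atoms: none
Why: Ueno–Stork radical cyclisation; the primary radical adds 5-exo-trig to C7 on the face of the tethering oxygen, so the O–C6/C7–C11 fusion is necessarily cis. The C8 radical is reduced by the stannane before it can reach another alkene.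

Step 21
Reactants: 32 tetracyclic ethyl acetal
Product: 33 lactone lacking the C11 methyl group
Conditions: CrO3, H2SO4, acetone–H2O, 0 °C
Reagents that add atoms: water, O
Why: Jones oxidation hydrolyses the ethyl acetal to the lactol and oxidises it to the γ-lactone in one operation. The ketone and the alkenes should survive short exposure at 0 °C.

Step 22
Reactants: 33 lactone lacking the C11 methyl group
Product: 35 the target CNP0385704.2, via lithium lactone enolate 34 (not isolated)
Conditions: LiN(iPr)2 (1.05 equiv), THF, −78 °C; MeI, −78 → −40 °C
Reagents that add atoms: iodomethane, CI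
Why: Lactone enolate alkylation; the lactone is the only enolisable carbonyl group, and iodomethane approaches enolate 34 from the convex face of the cis-fused bicycle (the face of H7). This gives the C11 methyl trans to C8, as in 35.

## Compound list

1 | (R)-carvone | CC1=CC[C@H](CC1=O)C(C)=C | starting material
2 | (5R)-5-(3-chloroprop-1-en-2-yl)-2-methylcyclohex-2-en-1-one | CC1=CC[C@H](CC1=O)C(CCl)=C | intermediate
3 | 4-methoxybenzyl alcohol | COc1ccc(CO)cc1 | starting material
4 | tributyl(iodomethyl)stannane | CCCC[Sn](CCCC)(CCCC)CI | starting material
5 | tributyl{[(4-methoxybenzyl)oxy]methyl}stannane | CCCC[Sn](CCCC)(CCCC)COCc1ccc(OC)cc1 | intermediate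
6 | [(4-methoxybenzyl)oxy]methyllithium (not isolated) | [Li]COCc1ccc(OC)cc1 | intermediate
7 | (5R)-5-(3-chloroprop-1-en-2-yl)-1-{[(4-methoxybenzyl)oxy]methyl}-2-methylcyclohex-2-en-1-ol, C1 epimers | CC1=CC[C@H](CC1(O)COCc2ccc(OC)cc2)C(CCl)=C | intermediate
8 | (5R)-5-(hexa-1,5-dien-2-yl)-1-{[(4-methoxybenzyl)oxy]methyl}-2-methylcyclohex-2-en-1-ol, C1 epimers | CC1=CC[C@H](CC1(O)COCc2ccc(OC)cc2)C(CCC=C)=C | intermediate
9 | (5R)-1-{[(4-methoxybenzyl)oxy]methyl}-2-methyl-5-(6-methylhepta-1,5-dien-2-yl)cyclohex-2-en-1-ol, C1 epimers | CC1=CC[C@H](CC1(O)COCc2ccc(OC)cc2)C(CCC=C(C)C)=C | intermediate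
10 | (5S)-3-{[(4-methoxybenzyl)oxy]methyl}-2-methyl-5-(6-methylhepta-1,5-dien-2-yl)cyclohex-2-en-1-one | C=C(CCC=C(C)C)[C@H]1CC(COCc2ccc(OC)cc2)=C(C)C(=O)C1 | intermediate
11 | methyl acrylate | C=CC(=O)OC | starting material
12 | lithium cross-conjugated dienolate of 10 (not isolated) | C=C(CCC=C(C)C)[C@H]1CC(COCc2ccc(OC)cc2)=C(C)C(O[Li])=C1 | intermediate
13 | lithium ester enolate of the mono-Michael adduct, C3 trans to the branch (not isolated) | C=C(CCC=C(C)C)[C@H]1CC(COCc2ccc(OC)cc2)=C(C)C(=O)[C@@H]1CC=C(OC)O[Li] | intermediate
14 | lithium C1=C10 enolate of the bicyclic adduct (not isolated) | C=C(CCC=C(C)C)[C@H]1C[C@]2(COCc3ccc(OC)cc3)[C@@H](C(=O)OC)C[C@H]1C(O[Li])=C2C | intermediate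
15 | bicyclo[2.2.2]octanone keto ester, C4 ester endo, C10–H | C=C(CCC=C(C)C)[C@H]1C[C@]2(COCc3ccc(OC)cc3)[C@@H](C(=O)OC)C[C@H]1C(=O)[C@@H]2C | intermediate
16 | potassium C1=C10 enolate of 15 (not isolated) | C=C(CCC=C(C)C)[C@H]1C[C@]2(COCc3ccc(OC)cc3)[C@@H](C(=O)OC)C[C@H]1C(O[K])=C2C | intermediate
17 | C10-allyl keto ester, allyl toward the C1′–C2′ bridge | C=C(CCC=C(C)C)[C@H]1C[C@]2(COCc3ccc(OC)cc3)[C@@H](C(=O)OC)C[C@H]1C(=O)[C@]2(C)CC=C | intermediate
18 | lithium ester enolate of 17 at C4 (not isolated) | C=C(CCC=C(C)C)[C@H]1C[C@]2(COCc3ccc(OC)cc3)C(=C(OC)O[Li])C[C@H]1C(=O)[C@]2(C)CC=C | intermediate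
19 | C4-phenylselanyl ester, C4 epimers | C=C(CCC=C(C)C)[C@H]1C[C@]2(COCc3ccc(OC)cc3)C([Se]c3ccccc3)(C(=O)OC)C[C@H]1C(=O)[C@]2(C)CC=C | intermediate
20 | selenoxide of 19 (not isolated) | C=C(CCC=C(C)C)[C@H]1C[C@]2(COCc3ccc(OC)cc3)C([Se](=O)c3ccccc3)(C(=O)OC)C[C@H]1C(=O)[C@]2(C)CC=C | intermediate
21 | C3=C4 enoate | C=C(CCC=C(C)C)[C@H]1C[C@]2(COCc3ccc(OC)cc3)C(C(=O)OC)=C[C@H]1C(=O)[C@]2(C)CC=C | intermediate
22 | diol, CH2OH on C4 and C1 carbinol (C1 epimers) | C=C(CCC=C(C)C)[C@H]1C[C@]2(COCc3ccc(OC)cc3)C(CO)=C[C@H]1C(O)[C@]2(C)CC=C | intermediate
23 | primary allylic mesylate of 22 (not isolated) | C=C(CCC=C(C)C)[C@H]1C[C@]2(COCc3ccc(OC)cc3)C(COS(C)(=O)=O)=C[C@H]1C(O)[C@]2(C)CC=C | intermediate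
24 | C4-methyl alkene, C1–OH, C6–OPMB | C=C(CCC=C(C)C)[C@H]1C[C@]2(COCc3ccc(OC)cc3)C(C)=C[C@H]1C(O)[C@]2(C)CC=C | intermediate
25 | C1,C6-diol | C=C(CCC=C(C)C)[C@H]1C[C@]2(CO)C(C)=C[C@H]1C(O)[C@]2(C)CC=C | intermediate
26 | keto aldehyde | C=C(CCC=C(C)C)[C@H]1C[C@]2(C=O)C(C)=C[C@H]1C(=O)[C@]2(C)CC=C | intermediate
27 | C6 vinyl carbinol, C6 epimers | C=C(CCC=C(C)C)[C@H]1C[C@]2(C(O)C=C)C(C)=C[C@H]1C(=O)[C@]2(C)CC=C | intermediate
28 | ring-B cyclohexenol, C6 epimers | C=C(CCC=C(C)C)[C@H]1C[C@]23C(C)=C[C@H]1C(=O)[C@]2(C)CC=CC3O | intermediate
29 | ring-B enone | C=C(CCC=C(C)C)[C@H]1C[C@]23C(C)=C[C@H]1C(=O)[C@]2(C)CC=CC3=O | intermediate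
30 | allylic alcohol, C6–OH syn to the C10 methyl | C=C(CCC=C(C)C)[C@H]1C[C@]23C(C)=C[C@H]1C(=O)[C@]2(C)CC=C[C@H]3O | intermediate
31 | bromoacetal, acetal carbon epimers | C=C(CCC=C(C)C)[C@H]1C[C@]23C(C)=C[C@H]1C(=O)[C@]2(C)CC=C[C@H]3OC(CBr)OCC | intermediate
32 | tetracyclic ethyl acetal, acetal carbon epimers | C=C(CCC=C(C)C)[C@H]1C[C@]23C(C)=C[C@H]1C(=O)[C@]2(C)CC[C@H]1CC(OCC)O[C@H]13 | intermediate
33 | lactone lacking the C11 methyl group | C=C(CCC=C(C)C)[C@H]1C[C@]23C(C)=C[C@H]1C(=O)[C@]2(C)CC[C@H]1CC(=O)O[C@H]13 | intermediate
34 | lithium enolate of lactone 33 (not isolated) | C=C(CCC=C(C)C)[C@H]1C[C@]23C(C)=C[C@H]1C(=O)[C@]2(C)CC[C@H]1C=C(O[Li])O[C@H]13 | intermediate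
35 | CNP0385704.2 | C=C(CCC=C(C)C)[C@H]1C[C@]23C(C)=C[C@H]1C(=O)[C@]2(C)CC[C@H]1[C@H](C)C(=O)O[C@H]13 | target

## Step count and least certain steps

Total: 22 steps. Longest linear sequence: 21 steps (step 1, then steps 3 to 22); step 2 is a side branch.

**Step 7 (key step).** The second Michael addition may stall at the stage of 13 because C5 is fully substituted, and the acrylate may oligomerise under anionic conditions; γ-deprotonation would erode regiocontrol. The fallback separates diene formation from cycloaddition. It sets out from 10: the dienolate is silylated (LiN(iPr)2, then Me3SiCl) to the trimethylsilyl dienol ether F1. A thermal Diels–Alder reaction with 11 (toluene, 110 °C) should give the silyl enol ether cycloadduct F2 with the same regiochemistry, endo ester and approach anti to the branch. Dilute HCl in THF then hydrolyses F2, and the route is rejoined at 15.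

**Step 8.** Carbon–carbon bond formation next to the quaternary C5 may be slow, O-allylation may take over, and the face selectivity may be eroded by the branch on the opposite side. The fallback uses decarboxylative allylation (Tsuji allylation). It sets out from 15: the potassium enolate is O-acylated with allyl chloroformate to the allyl enol carbonate F3. The zerovalent palladium complex Pd(PPh3)4 (catalytic, THF, rt) ionises it to an enolate/π-allyl ion pair that recombines at carbon with decarboxylation. The route is rejoined at 17.

**Step 12.** Hydride may attack in the SN2′ sense and give an exocyclic methylene, or the allylic sulfonate may ionise before reduction. The fallback sets out from 22: selective acetylation of the primary hydroxyl (Ac2O, pyridine, 0 °C) gives the allylic acetate F4. Reduction with Pd(PPh3)4 and LiEt3BH delivers hydride to the less hindered, exocyclic terminus of the π-allyl complex. The route is rejoined at 24.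

**Step 18.** Facial selectivity may be poor, because the axial C1′ methylene next to the carbonyl opposes the bias exerted by the C10 methyl; over-reduction at C1 is a lesser concern. The fallback changes the order of bond formation and sets out from 29. Conjugate reduction with LiB(sBu)3H (THF, −78 °C) gives the C6 enolate regiospecifically, and trapping with methyl bromoacetate gives the C7-alkylated keto ester F5; its equatorial epimer, with C11 syn to the C10 methyl, is the more stable one and can be reached by base equilibration, since C7 is the only enolisable position. Reduction of the saturated C6 ketone with the same bulky borohydride, which approaches equatorially and away from the axial C10 methyl, gives the axial alkoxide; this closes onto the ester. The route is rejoined at 33, bypassing 30 to 32.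

**Step 21.** Aqueous sulfuric acid may hydrate or cyclise the alkenes of the branch before the oxidation is complete. The fallback sets out from 32: hydrolysis under mild acid (AcOH–THF–H2O, 40 °C) gives the lactol F6, which is oxidised under neutral conditions with Ag2CO3 on Celite (Fetizon oxidation, benzene, 80 °C). The route is rejoined at 33.

## Further compounds

F1 | step 7 | trimethylsilyl dienol ether of 10 (2-silyloxy-1,3-diene) | C=C(CCC=C(C)C)[C@H]1CC(COCc2ccc(OC)cc2)=C(C)C(O[Si](C)(C)C)=C1
F2 | step 7 | silyl enol ether cycloadduct (C1=C10 trimethylsilyl enol ether of 15) | C=C(CCC=C(C)C)[C@H]1C[C@]2(COCc3ccc(OC)cc3)[C@@H](C(=O)OC)C[C@H]1C(O[Si](C)(C)C)=C2C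
F3 | step 8 | allyl enol carbonate of 15 | C=C(CCC=C(C)C)[C@H]1C[C@]2(COCc3ccc(OC)cc3)[C@@H](C(=O)OC)C[C@H]1C(OC(=O)OCC=C)=C2C
F4 | step 12 | primary allylic acetate of 22 | C=C(CCC=C(C)C)[C@H]1C[C@]2(COCc3ccc(OC)cc3)C(COC(C)=O)=C[C@H]1C(O)[C@]2(C)CC=C
F5 | step 18 | C7-(methoxycarbonylmethyl) C6 ketone, arm syn to the C10 methyl | C=C(CCC=C(C)C)[C@H]1C[C@]23C(C)=C[C@H]1C(=O)[C@]2(C)CC[C@@H](CC(=O)OC)C3=O
F6 | step 21 | lactol from hydrolysis of 32 | C=C(CCC=C(C)C)[C@H]1C[C@]23C(C)=C[C@H]1C(=O)[C@]2(C)CC[C@H]1CC(O)O[C@H]13
A1 | alternative 1 | tricyclic 1,6-diketone with ring B closed | C=C(CCC=C(C)C)[C@H]1C[C@]23C(C)=C[C@H]1C(=O)[C@]2(C)CCCC3=O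
A2 | alternative 1 | C5 propenoyl, C10 carboxymethyl acid | C=C(CCC=C(C)C)[C@H]1C[C@]2(C(=O)C=C)C(C)=C[C@H]1C(=O)[C@]2(C)CC(=O)O
A3 | alternative 2 | C1′-hydroxy derivative of the target | C=C(CCC=C(C)C)[C@H]1[C@@H](O)[C@]23C(C)=C[C@H]1C(=O)[C@]2(C)CC[C@H]1[C@H](C)C(=O)O[C@H]13
A4 | alternative 2 | C5-formyl cyclohexenone lactone with (Z)-alkenyl chain on C2 | O=C[C@]12C(C)=C[C@H](/C=C(/C)CCC=C(C)C)C(=O)[C@]1(C)CC[C@H]3[C@H](C)C(=O)O[C@@H]23
A5 | alternative 3 | tricyclic keto ester silyl ether with ring B closed | C=C(CCC=C(C)C)[C@H]1C[C@]23[C@@H](C(=O)OC)C[C@H]1C(=O)[C@]2(C)CCC[C@@H]3O[Si](C)(C)C(C)(C)C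
A6 | alternative 3 | bicyclic keto ester with 1-silyloxy-4-iodobutyl chain on C5 | C=C(CCC=C(C)C)[C@H]1C[C@]2([C@H](CCCI)O[Si](C)(C)C(C)(C)C)[C@@H](C(=O)OC)C[C@H]1C(=O)C2C
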